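The violet run at 20.0 min keeps 0.4% of its D and shows 8.5% Q, so 91.1% of the charge sits unseen, in an intermediate called X here. D falls as a pseudo-first-order curve, with a constant read as 0.169 min⁻¹ in the amber flask and 0.264 min⁻¹ in the violet run. Their ratio of 1.56 stands beside a Z ratio of 1.54, so Z makes X.

| flask | D | G | Z | J | remark |
|---|---|---|---|---|---|
| amber | 20 mM | 1.5 equiv | 1.3 mol% | 0.5 mol% | the very flask that is asked about, followed so far |
| violet | 20 mM | 1.5 equiv | 2 mol% | 0.5 mol% | run made earlier |
| flask | 20 mM | 1.50 equiv | 1.3 mol% | 0.5 mol% |  |

| run | time / min | Q / % | D / % |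
|---|---|---|---|
| amber | 0.500 | 0 | 91.8 |
| amber | 1.33 | 1.0 | 80.2 |
| amber | 2.50 | 0.2 | 64.6 |
| amber | 4.00 | 0.9 | 50.7 |
| amber | 5.00 | 0.2 | 42.8 |
| amber | 8.00 | 2.2 | 25.3 |
| amber | 10.0 | 2.5 | 18.4 |
| violet | 1.00 | 0.4 | 76.9 |
| violet | 3.00 | 0.6 | 45.4 |
| violet | 6.00 | 1.4 | 20.3 |
| violet | 10.0 | 3.3 | 7.6 |
| violet | 12.0 | 4.8 | 4.2 |
| violet | 15.0 | 5.3 | 1.7 |
| violet | 20.0 | 8.5 | 0.4 |

(standard deviation of a reading: 0.5 percentage points)

- "the catalyst" is Z with its forms; J is a second catalyst
- no earlier run changes the charge of G; that part of a forecast is a guess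

1. apparent order in Z when 10% of the D are converted (percent change of the rate of making Q for one percent more Z charged)
2. apparent order in G when 10% of the D are converted (percent change of the rate of making Q for one percent more G charged)

This reckoning freezes X's clearing constant, the fraction of standing X turned into Q per minute. Late in the violet run, Q is taken as a straight line from the mean life of D, 3.79 min, up to the last reading, which gives a clearing constant of 0.00524 min⁻¹. The Q curve of the amber flask therefore starts flat, bends near 5.92 min, and then climbs with that slope. It should pass 2.71% at 10.0 min, where 2.5% was read, and reach 12.6% at 30.0 min. In the amber flask the mark of 10% conversion is reckoned at 0.623 min. Z moves that time, but X at the mark is practically the D converted, so this reckoning puts the order in Z at 0. No run varies G, and the guess here is order 1.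

The forecast gives 0 in Z and 0.8 in G, the latter near 1 but “possibly reduced by saturation”; on G it stands below this reckoning.

The amber flask gives 0.0018 in Z and 1.0 in G.

    D + Z → Z + X (k = 680 M⁻¹ min⁻¹)
    G + J + X → J + Q (k = 1800 M⁻² min⁻¹)
    Z ⇌ E (K = 8.00, k = 0.00920 min⁻¹)

With twice the Z, the time to the mark becomes 0.499 of its value. In the amber flask, the clearing constant gives X a half-life of 132 min, far longer than the 4.1 min half-life of D at 3.94 min. At 30.0 min the amber flask holds 87.3% X and 11.7% Q.

The runs were generated by integration for substances that don't exist, and the scatter is random.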